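The bromochlorocyclohexane ring is closed last, at C6–C11, by a bromiranium‑relayed spirocyclisation (step 10) in a 15‑step route. Two points are weaker than the rest: step 10 is a proposed new method, and the ring A stereocentres C3/C4 depend on a catalyst‑controlled dynamic reduction (step 14) because ring B gives ring A no usable facial bias.

Numbering: ring A = C1(=CH2), C2, C3(OAc), C4(Br), C5(Me2), C6 (spiro); ring B = C6, C7, C8, C9(Me,Cl), C10(Br), C11. Ring B is closed last, at C6–C11. The key step exploits the vicinal pair C10(Br)–C11: a primary triflate at C11 is expelled by the C10 bromine and the bromiranium ion is opened at C11 by C6 of a dimedone‑derived silyl dienol ether. One operation forms ring B and the quaternary spiro centre and relays the catalytically set C9/C10 configuration to C6. The precursor is a 1‑alkoxy‑3‑silyloxycyclohexadiene carrying an acyclic bromochlorohydrin chain at C6. C3 and C4 follow by catalyst‑controlled dynamic reduction.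

Key step: step 10

Remark on the chemistry: seen from ring A, the C7 and C11 arms of ring B are near mirror images (the C10 bromine is equatorial and points away), so C3/C4 cannot be relayed from C6 by substrate control; they are set by a chiral catalyst in step 14.
Assumption: 1 and 8 are commercial; the antipode of the Schiff‑base ligand (step 4) and of the ruthenium catalyst (step 14) that gives the stated configuration is fixed in a pilot run.

Step 1
Reactants: 1 tert‑butyl(but‑3‑yn‑1‑yloxy)dimethylsilane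
Product: 2 methyl 5‑[(tert‑butyldimethylsilyl)oxy]pent‑2‑ynoate
Conditions: n‑BuLi, THF, −78 °C; then ClCO2Me, −78 → 0 °C
Reagents that add atoms: methyl chloroformate, COC(=O)Cl
Why: Acylation of a lithium acetylide with a chloroformate is a standard ynoate synthesis and the silyl ether is inert to it.

Step 2
Reactants: 2 methyl 5‑[(tert‑butyldimethylsilyl)oxy]pent‑2‑ynoate
Product: 3 methyl (2Z)‑5‑[(tert‑butyldimethylsilyl)oxy]‑3‑methylpent‑2‑enoate
Conditions: Me2CuLi (CuI, 2 MeLi), THF, −78 °C; MeOH quench at −78 °C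
Reagents that add atoms: lithium dimethylcuprate, [Li+].C[Cu-]C
Why: Syn‑carbocupration (conjugate addition of a Gilman cuprate to an ynoate) and protonation of the vinylcopper at −78 °C place the new methyl cis to H, so the CH2CH2OTBS chain and the ester end up cis, the Z geometry needed for the later anti addition.

Step 3
Reactants: 3 methyl (2Z)‑5‑[(tert‑butyldimethylsilyl)oxy]‑3‑methylpent‑2‑enoate
Product: 4 (2Z)‑5‑[(tert‑butyldimethylsilyl)oxy]‑3‑methylpent‑2‑en‑1‑ol
Conditions: DIBAL‑H, CH2Cl2, −78 °C; Rochelle salt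
Reagents that add atoms: none
Why: DIBAL‑H 1,2‑reduction of an enoate to the allylic alcohol does not touch the trisubstituted Z double bond or the silyl ether.

Step 4
Reactants: 4 (2Z)‑5‑[(tert‑butyldimethylsilyl)oxy]‑3‑methylpent‑2‑en‑1‑ol
Product: 5 (2R,3R)‑2‑bromo‑5‑[(tert‑butyldimethylsilyl)oxy]‑3‑chloro‑3‑methylpentan‑1‑ol
Conditions: NBS, ClTi(Oi‑Pr)3, chiral tridentate Schiff‑base ligand from 2‑amino‑1,1,2‑triphenylethanol (20 mol %), hexanes, −20 °C
Reagents that add atoms: N‑bromosuccinimide, O=C1CCC(=O)N1Br; chlorotitanium triisopropoxide, CC(C)O[Ti](Cl)(OC(C)C)OC(C)C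
Why: Catalytic enantioselective bromochlorination of an allylic alcohol: the titanium‑bound alcohol and the chiral ligand control the face on which bromine enters, chloride opens the bromiranium anti at the tertiary carbon, and anti addition to the Z alkene gives the like (2R,3R) pair, i.e. both halogen‑bearing stereocentres (C10 and C9 of the target) in one event.

Step 5
Reactants: 5 (2R,3R)‑2‑bromo‑5‑[(tert‑butyldimethylsilyl)oxy]‑3‑chloro‑3‑methylpentan‑1‑ol
Product: 6 (2R,3R)‑2‑bromo‑5‑[(tert‑butyldimethylsilyl)oxy]‑3‑chloro‑3‑methylpentyl pivalate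
Conditions: PivCl, pyridine, DMAP (cat.), CH2Cl2, 0 °C
Reagents that add atoms: pivaloyl chloride, CC(C)(C)C(=O)Cl
Why: Pyridine/DMAP acylation of the primary alcohol is too weakly basic to close the bromohydrin to an epoxide, and the pivalate is chosen because it survives lithium amides and enolates.

Step 6
Reactants: 6 (2R,3R)‑2‑bromo‑5‑[(tert‑butyldimethylsilyl)oxy]‑3‑chloro‑3‑methylpentyl pivalate
Product: 7 (2R,3R)‑2‑bromo‑3‑chloro‑5‑hydroxy‑3‑methylpentyl pivalate
Conditions: HF·pyridine, THF/pyridine, 0 °C → rt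
Reagents that add atoms: none
Why: Buffered fluoride cleavage of the primary TBS ether leaves the pivalate, the secondary bromide and the tertiary chloride untouched.

Step 7
Reactants: 8 dimedone (5,5‑dimethylcyclohexane‑1,3‑dione)
Product: 9 5,5‑dimethyl‑3‑(2‑methylpropoxy)cyclohex‑2‑en‑1‑one
Conditions: i‑BuOH, p‑TsOH (cat.), toluene, reflux, Dean–Stark
Reagents that add atoms: 2‑methylpropan‑1‑ol, CC(C)CO
Why: Acid‑catalysed enol ether formation from a cyclic 1,3‑dione with azeotropic removal of water gives the vinylogous ester that blocks C2 and directs enolisation to C6.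

Step 8
Reactants: 7 (2R,3R)‑2‑bromo‑3‑chloro‑5‑hydroxy‑3‑methylpentyl pivalate; 9 5,5‑dimethyl‑3‑(2‑methylpropoxy)cyclohex‑2‑en‑1‑one
Product: 11 6‑[(3R,4R)‑4‑bromo‑3‑chloro‑3‑methyl‑5‑(pivaloyloxy)pentyl]‑5,5‑dimethyl‑3‑(2‑methylpropoxy)cyclohex‑2‑en‑1‑one (both C6 epimers), via primary triflate 10 (not isolated)
Conditions: 7: Tf2O, 2,6‑lutidine, CH2Cl2, −78 °C; 9: LDA, THF, −78 °C; then cold 10, −78 → −40 °C
Reagents that add atoms: none
Why: Kinetic α′‑deprotonation of the vinylogous ester (Stork–Danheiser alkylation) and SN2 reaction with the unhindered primary triflate at −78 °C form the C6–C7 bond fast enough that the pivalate and the halides are not attacked; C6 forms as an epimer mixture that is erased in step 9.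

Step 9
Reactants: 11 6‑[(3R,4R)‑4‑bromo‑3‑chloro‑3‑methyl‑5‑(pivaloyloxy)pentyl]‑5,5‑dimethyl‑3‑(2‑methylpropoxy)cyclohex‑2‑en‑1‑one
Product: 13 (2R,3R)‑2‑bromo‑5‑[2‑[(tert‑butyldimethylsilyl)oxy]‑6,6‑dimethyl‑4‑(2‑methylpropoxy)cyclohexa‑1,3‑dien‑1‑yl]‑3‑chloro‑3‑methylpentan‑1‑ol, via silyl dienol ether pivalate 12 (not isolated)
Conditions: LDA, THF, −78 °C; TBSOTf; then DIBAL‑H, −78 °C; Rochelle salt
Reagents that add atoms: tert‑butyldimethylsilyl triflate, CC(C)(C)[Si](C)(C)OS(=O)(=O)C(F)(F)F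
Why: A second kinetic α′‑deprotonation and O‑silylation give the cross‑conjugated 1‑alkoxy‑3‑silyloxydiene, which masks the ketone so that DIBAL‑H can cleave the pivalate reductively without base, the aluminium alkoxide of the bromohydrin being too unreactive at −78 °C to form an epoxide.

Step 10
Reactants: 13 (2R,3R)‑2‑bromo‑5‑[2‑[(tert‑butyldimethylsilyl)oxy]‑6,6‑dimethyl‑4‑(2‑methylpropoxy)cyclohexa‑1,3‑dien‑1‑yl]‑3‑chloro‑3‑methylpentan‑1‑ol
Product: 16 (6S,9R,10R)‑10‑bromo‑9‑chloro‑5,5,9‑trimethyl‑3‑(2‑methylpropoxy)spiro[5.5]undec‑2‑en‑1‑one, via primary triflate 14 (not isolated), via bromiranium triflate 15 (not isolated)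
Conditions: Tf2O (1.05 equiv), 2,6‑di‑tert‑butyl‑4‑methylpyridine, CH2Cl2, −78 → −20 °C
Reagents that add atoms: none
Why: Proposed new method: O‑triflation of the primary alcohol is followed by backside displacement of triflate by the neighbouring C10 bromine, and the bromiranium ion is opened at its primary carbon C11 by C6 of the silyl dienol ether, after which the silyloxyallyl cation gives its silyl group to triflate and returns the vinylogous ester. The closest known reactions are the stereospecific solvolytic cyclisations of enantioenriched bromochlorides through bromiranium ions and the alkylation of silyl enol ethers by SN1‑type electrophiles. Ring B closes in the 6‑endo mode with respect to the three‑membered bromiranium (attack at the distal carbon, both of its carbons ending in the new ring) through a chair‑like transition state. Because the opening must be anti, the C10–Br bond lies antiperiplanar to the forming C6–C11 bond and is equatorial in that chair (Cl equatorial, 9‑methyl axial), and the bulky C5 (CMe2) side of the planar nucleophile takes the pseudo‑equatorial site while C1 takes the axial one, so C9/C10 dictate the configuration of the new quaternary centre C6 as drawn (Br cis to C5). The step needs attack at C11 and not at C10 (C10 is flanked by the quaternary, chlorine‑bearing C9 and would give a five‑membered ring), ionisation at C11 and not of the tertiary chloride (a triflate in CH2Cl2 at low temperature against a chloride that needs a protic ionising solvent), and no direct SN2 by the dienol ether (which could only pass through the chair with axial Br and would give the C6 epimer, but should be far slower at this hindered carbon than the intramolecular bromine).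

Step 11
Reactants: 16 (6S,9R,10R)‑10‑bromo‑9‑chloro‑5,5,9‑trimethyl‑3‑(2‑methylpropoxy)spiro[5.5]undec‑2‑en‑1‑one
Product: 17 (6S,9R,10R)‑10‑bromo‑9‑chloro‑1,5,5,9‑tetramethylspiro[5.5]undec‑1‑en‑3‑one
Conditions: MeLi, CeCl3, THF, −78 °C; then 1 M HCl, 0 °C → rt
Reagents that add atoms: methyllithium, [Li]C; water, O
Why: Stork–Danheiser transposition: the weakly basic organocerium adds 1,2 to the hindered vinylogous ester carbonyl without eliminating HCl or HBr, and acid hydrolysis with loss of water gives the isophorone‑type enone.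

Step 12
Reactants: 17 (6S,9R,10R)‑10‑bromo‑9‑chloro‑1,5,5,9‑tetramethylspiro[5.5]undec‑1‑en‑3‑one
Product: 19 (6R,9R,10R)‑4,10‑dibromo‑9‑chloro‑1,5,5,9‑tetramethylspiro[5.5]undec‑1‑en‑3‑one (C4 epimers), via kinetic silyl enol ether 18 (not isolated)
Conditions: LDA, TMSCl, THF, −78 °C; then NBS, THF, −78 → 0 °C
Reagents that add atoms: N‑bromosuccinimide, O=C1CCC(=O)N1Br
Why: Kinetic α′‑enolisation of the enone (C4 is its only α′ position, as in isophorone), trapping as the cross‑conjugated silyl enol ether and electrophilic bromination place bromine at C4; no facial bias is expected from ring B, so both C4 epimers should form and are funnelled in step 14.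

Step 13
Reactants: 19 (6R,9R,10R)‑4,10‑dibromo‑9‑chloro‑1,5,5,9‑tetramethylspiro[5.5]undec‑1‑en‑3‑one
Product: 21 (6R,9R,10R)‑4,10‑dibromo‑9‑chloro‑5,5,9‑trimethyl‑1‑methylidenespiro[5.5]undecan‑3‑one (C4 epimers), via exocyclic silyl dienol ether 20 (not isolated)
Conditions: TMSOTf, Et3N, CH2Cl2, 0 °C; then TBAF/AcOH (1:1), THF, −78 °C
Reagents that add atoms: none
Why: Soft enolisation removes a proton from the C1 methyl group (the neopentyl C4–H is shielded) to give the linear silyl dienol ether, and fluoride‑induced desilylation in the presence of acetic acid protonates the dienolate at the α carbon C2, a kinetic deconjugation that leaves the exocyclic methylene.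

Step 14
Reactants: 21 (6R,9R,10R)‑4,10‑dibromo‑9‑chloro‑5,5,9‑trimethyl‑1‑methylidenespiro[5.5]undecan‑3‑one
Product: 22 (3S,4R,6R,9R,10R)‑4,10‑dibromo‑9‑chloro‑5,5,9‑trimethyl‑1‑methylidenespiro[5.5]undecan‑3‑ol
Conditions: RuCl(p‑cymene)[(S,S)‑TsDPEN] (3 mol %), HCO2H/Et3N (5:2), EtOAc, 0 °C
Reagents that add atoms: none
Why: Noyori–Ikariya asymmetric transfer hydrogenation with dynamic kinetic resolution of a cyclic α‑halo ketone: the C4 epimers interconvert through the enol, the chiral catalyst reduces one of them faster, and hydride adds to the face that gives the cis‑bromohydrin, so C4 (R) and C3 (S) are set together under catalyst control.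

Step 15
Reactants: 22 (3S,4R,6R,9R,10R)‑4,10‑dibromo‑9‑chloro‑5,5,9‑trimethyl‑1‑methylidenespiro[5.5]undecan‑3‑ol
Product: 23 (3S,4R,6R,9R,10R)‑4,10‑dibromo‑9‑chloro‑5,5,9‑trimethyl‑1‑methylidenespiro[5.5]undecan‑3‑yl acetate
Conditions: Ac2O, DMAP, pyridine, CH2Cl2, rt
Reagents that add atoms: acetic anhydride, CC(=O)OC(C)=O
Why: DMAP‑catalysed acetylation of the hindered secondary alcohol changes no stereocentre and gives the target.

Compound list
1 | tert‑butyl(but‑3‑yn‑1‑yloxy)dimethylsilane | C#CCCO[Si](C)(C)C(C)(C)C | starting material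
2 | methyl 5‑[(tert‑butyldimethylsilyl)oxy]pent‑2‑ynoate | COC(=O)C#CCCO[Si](C)(C)C(C)(C)C | intermediate
3 | methyl (2Z)‑5‑[(tert‑butyldimethylsilyl)oxy]‑3‑methylpent‑2‑enoate | COC(=O)/C=C(/C)CCO[Si](C)(C)C(C)(C)C | intermediate
4 | (2Z)‑5‑[(tert‑butyldimethylsilyl)oxy]‑3‑methylpent‑2‑en‑1‑ol | OC/C=C(/C)CCO[Si](C)(C)C(C)(C)C | intermediate
5 | (2R,3R)‑2‑bromo‑5‑[(tert‑butyldimethylsilyl)oxy]‑3‑chloro‑3‑methylpentan‑1‑ol | OC[C@@H](Br)[C@](C)(Cl)CCO[Si](C)(C)C(C)(C)C | intermediate
6 | (2R,3R)‑2‑bromo‑5‑[(tert‑butyldimethylsilyl)oxy]‑3‑chloro‑3‑methylpentyl pivalate | CC(C)(C)C(=O)OC[C@@H](Br)[C@](C)(Cl)CCO[Si](C)(C)C(C)(C)C | intermediate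
7 | (2R,3R)‑2‑bromo‑3‑chloro‑5‑hydroxy‑3‑methylpentyl pivalate | CC(C)(C)C(=O)OC[C@@H](Br)[C@](C)(Cl)CCO | intermediate
8 | dimedone (5,5‑dimethylcyclohexane‑1,3‑dione) | CC1(C)CC(=O)CC(=O)C1 | starting material
9 | 5,5‑dimethyl‑3‑(2‑methylpropoxy)cyclohex‑2‑en‑1‑one | CC(C)COC1=CC(=O)CC(C)(C)C1 | intermediate
10 | (3R,4R)‑4‑bromo‑3‑chloro‑3‑methyl‑5‑(pivaloyloxy)pentyl trifluoromethanesulfonate | CC(C)(C)C(=O)OC[C@@H](Br)[C@](C)(Cl)CCOS(=O)(=O)C(F)(F)F | intermediate
11 | 6‑[(3R,4R)‑4‑bromo‑3‑chloro‑3‑methyl‑5‑(pivaloyloxy)pentyl]‑5,5‑dimethyl‑3‑(2‑methylpropoxy)cyclohex‑2‑en‑1‑one (C6 epimers) | CC(C)COC1=CC(=O)C(CC[C@@](C)(Cl)[C@H](Br)COC(=O)C(C)(C)C)C(C)(C)C1 | intermediate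
12 | (2R,3R)‑2‑bromo‑5‑[2‑[(tert‑butyldimethylsilyl)oxy]‑6,6‑dimethyl‑4‑(2‑methylpropoxy)cyclohexa‑1,3‑dien‑1‑yl]‑3‑chloro‑3‑methylpentyl pivalate | CC(C)COC1=CC(O[Si](C)(C)C(C)(C)C)=C(CC[C@@](C)(Cl)[C@H](Br)COC(=O)C(C)(C)C)C(C)(C)C1 | intermediate
13 | (2R,3R)‑2‑bromo‑5‑[2‑[(tert‑butyldimethylsilyl)oxy]‑6,6‑dimethyl‑4‑(2‑methylpropoxy)cyclohexa‑1,3‑dien‑1‑yl]‑3‑chloro‑3‑methylpentan‑1‑ol | CC(C)COC1=CC(O[Si](C)(C)C(C)(C)C)=C(CC[C@@](C)(Cl)[C@H](Br)CO)C(C)(C)C1 | intermediate
14 | primary triflate of 13 | CC(C)COC1=CC(O[Si](C)(C)C(C)(C)C)=C(CC[C@@](C)(Cl)[C@H](Br)COS(=O)(=O)C(F)(F)F)C(C)(C)C1 | intermediate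
15 | bromiranium triflate from 14 (C10–C11 bridged by Br+) | CC(C)COC1=CC(O[Si](C)(C)C(C)(C)C)=C(CC[C@@](C)(Cl)[C@H]2C[Br+]2)C(C)(C)C1.[O-]S(=O)(=O)C(F)(F)F | intermediate
16 | (6S,9R,10R)‑10‑bromo‑9‑chloro‑5,5,9‑trimethyl‑3‑(2‑methylpropoxy)spiro[5.5]undec‑2‑en‑1‑one | O=C1C=C(OCC(C)C)CC(C)(C)[C@@]12CC[C@@](C)(Cl)[C@H](Br)C2 | intermediate
17 | (6S,9R,10R)‑10‑bromo‑9‑chloro‑1,5,5,9‑tetramethylspiro[5.5]undec‑1‑en‑3‑one | CC1=CC(=O)CC(C)(C)[C@@]12CC[C@@](C)(Cl)[C@H](Br)C2 | intermediate
18 | 3‑trimethylsilyloxy‑1,3‑diene (kinetic silyl enol ether of 17) | CC1=CC(O[Si](C)(C)C)=CC(C)(C)[C@@]12CC[C@@](C)(Cl)[C@H](Br)C2 | intermediate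
19 | (6R,9R,10R)‑4,10‑dibromo‑9‑chloro‑1,5,5,9‑tetramethylspiro[5.5]undec‑1‑en‑3‑one (C4 epimers) | CC1=CC(=O)C(Br)C(C)(C)[C@@]12CC[C@@](C)(Cl)[C@H](Br)C2 | intermediate
20 | 1‑methylidene‑3‑trimethylsilyloxy‑2‑ene (linear silyl dienol ether of 19) | C=C1C=C(O[Si](C)(C)C)C(Br)C(C)(C)[C@@]12CC[C@@](C)(Cl)[C@H](Br)C2 | intermediate
21 | (6R,9R,10R)‑4,10‑dibromo‑9‑chloro‑5,5,9‑trimethyl‑1‑methylidenespiro[5.5]undecan‑3‑one (C4 epimers) | C=C1CC(=O)C(Br)C(C)(C)[C@@]12CC[C@@](C)(Cl)[C@H](Br)C2 | intermediate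
22 | (3S,4R,6R,9R,10R)‑4,10‑dibromo‑9‑chloro‑5,5,9‑trimethyl‑1‑methylidenespiro[5.5]undecan‑3‑ol | C=C1C[C@H](O)[C@H](Br)C(C)(C)[C@@]12CC[C@@](C)(Cl)[C@H](Br)C2 | intermediate
23 | (3S,4R,6R,9R,10R)‑4,10‑dibromo‑9‑chloro‑5,5,9‑trimethyl‑1‑methylidenespiro[5.5]undecan‑3‑yl acetate | C=C1C[C@H](OC(C)=O)[C@H](Br)C(C)(C)[C@@]12CC[C@@](C)(Cl)[C@H](Br)C2 | target

Total step count: 15
Longest linear sequence: 14 steps (steps 1–6 and 8–15; step 7 is the one‑step side branch)

Steps most likely to fail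

1. Step 10 (Proposed new method).
What may go wrong: ionisation or capture at the wrong site. The tertiary chloride may be lost with elimination, the bromiranium may be opened at C10 to a cyclopentane, or the dienol ether may be triflylated or protodesilylated before the alkyl triflate forms.
Fallback (known chemistry, ring B still closed last but at C6–C7): it sets out from 5 and 9 and comes back at 16. Alcohol 5 would be converted with Tf2O/2,6‑lutidine into (2R,3R)‑2‑bromo‑5‑[(tert‑butyldimethylsilyl)oxy]‑3‑chloro‑3‑methylpentyl triflate F1. The lithium enolate of 9 would be alkylated with it at C6 to give the C6–C11‑linked vinylogous ester F2. HF·pyridine would free the C7 alcohol F3, and iodine/PPh3/imidazole (Appel reaction) would give the primary iodide F4. KHMDS in THF (−78 → 0 °C) would then close ring B by a classical intramolecular 6‑exo‑tet enolate alkylation to 16. The chair with equatorial Br (no 1,3‑diaxial contact with the enolate carbon C1) and equatorial C5 is expected to be preferred, though less strictly than in step 10.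

2. Step 14.
What may go wrong: epimerisation at the neopentyl C4 may be slow relative to reduction (incomplete dynamic resolution), the catalyst may discriminate poorly on a purely aliphatic ketone, and the exocyclic double bond may migrate into conjugation in the buffered medium.
Fallback: it sets out from 21 and comes back at 22. Luche reduction (NaBH4, CeCl3, MeOH, −78 °C) would give the two cis‑bromohydrins by local substrate control, 22 and its ring A diastereomer (3R,4S,6R,9R,10R)‑bromohydrin F5. A lipase‑catalysed acylation (Pseudomonas cepacia lipase, vinyl butanoate) is expected to esterify the (3R) carbinol preferentially to the butanoate F6, and unreacted 22 would be separated and taken into step 15. This is a resolution and gives up the material that ends as F6.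

3. Step 13.
What may go wrong: enolisation toward C4 instead of the methyl group, γ‑ instead of α‑protonation of the dienolate (return to 19), or loss of bromide from the α‑bromo silyl dienol ether.
Fallback: it sets out from 16 and comes back at 21, replacing steps 11–13. The extended enolate of 16 (LDA, THF, −78 °C; only C4 carries acidic hydrogens) would be brominated with NBS at the γ carbon to give the 4‑bromo vinylogous ester F7. Me3SiCH2Li/CeCl3 would add to C1 to give the β‑hydroxysilane F8. Aqueous oxalic acid would then effect Peterson elimination to the exocyclic methylene and hydrolysis of the dienol ether with α‑protonation, giving 21.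

Further compounds
F1 | step 10 | (2R,3R)‑2‑bromo‑5‑[(tert‑butyldimethylsilyl)oxy]‑3‑chloro‑3‑methylpentyl trifluoromethanesulfonate | FC(F)(F)S(=O)(=O)OC[C@@H](Br)[C@](C)(Cl)CCO[Si](C)(C)C(C)(C)C
F2 | step 10 | 6‑[(2R,3R)‑2‑bromo‑5‑[(tert‑butyldimethylsilyl)oxy]‑3‑chloro‑3‑methylpentyl]‑5,5‑dimethyl‑3‑(2‑methylpropoxy)cyclohex‑2‑en‑1‑one (C6 epimers) | CC(C)COC1=CC(=O)C(C[C@@H](Br)[C@](C)(Cl)CCO[Si](C)(C)C(C)(C)C)C(C)(C)C1
F3 | step 10 | 6‑[(2R,3R)‑2‑bromo‑3‑chloro‑5‑hydroxy‑3‑methylpentyl]‑5,5‑dimethyl‑3‑(2‑methylpropoxy)cyclohex‑2‑en‑1‑one (C6 epimers) | CC(C)COC1=CC(=O)C(C[C@@H](Br)[C@](C)(Cl)CCO)C(C)(C)C1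
F4 | step 10 | 6‑[(2R,3R)‑2‑bromo‑3‑chloro‑5‑iodo‑3‑methylpentyl]‑5,5‑dimethyl‑3‑(2‑methylpropoxy)cyclohex‑2‑en‑1‑one (C6 epimers) | CC(C)COC1=CC(=O)C(C[C@@H](Br)[C@](C)(Cl)CCI)C(C)(C)C1
F5 | step 14 | (3R,4S,6R,9R,10R)‑4,10‑dibromo‑9‑chloro‑5,5,9‑trimethyl‑1‑methylidenespiro[5.5]undecan‑3‑ol | C=C1C[C@@H](O)[C@@H](Br)C(C)(C)[C@@]12CC[C@@](C)(Cl)[C@H](Br)C2
F6 | step 14 | (3R,4S,6R,9R,10R)‑4,10‑dibromo‑9‑chloro‑5,5,9‑trimethyl‑1‑methylidenespiro[5.5]undecan‑3‑yl butanoate | C=C1C[C@@H](OC(=O)CCC)[C@@H](Br)C(C)(C)[C@@]12CC[C@@](C)(Cl)[C@H](Br)C2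
F7 | step 13 | (6S,9R,10R)‑4,10‑dibromo‑9‑chloro‑5,5,9‑trimethyl‑3‑(2‑methylpropoxy)spiro[5.5]undec‑2‑en‑1‑one (C4 epimers) | O=C1C=C(OCC(C)C)C(Br)C(C)(C)[C@@]12CC[C@@](C)(Cl)[C@H](Br)C2
F8 | step 13 | (6S,9R,10R)‑4,10‑dibromo‑9‑chloro‑5,5,9‑trimethyl‑3‑(2‑methylpropoxy)‑1‑[(trimethylsilyl)methyl]spiro[5.5]undec‑2‑en‑1‑ol (C1 and C4 epimers) | C[Si](C)(C)CC1(O)C=C(OCC(C)C)C(Br)C(C)(C)[C@@]12CC[C@@](C)(Cl)[C@H](Br)C2
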